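## The problem

The target 17 is a single cyclohex-4-ene ring whose only carbon branch is the one-carbon arm C7 on C1. With the ring numbered C1 (tertiary carbinol bearing C7H2OBz), C2 (OAc), C3 (OBz), C4=C5 and C6 (OMe), the configuration is (1R,2S,3R,6S). C1-OH and C2-OAc are cis on one face; C3-OBz and C6-OMe are cis to each other on the other face. The C3/C6 pair, once set, can therefore send a reagent to the opposite face of a C1=C2 alkene, and only one absolute stereochemical decision is needed. The five oxygen functions are of four kinds and sit on neighbouring carbons. Acyl migration under base, ionisation of the allylic C3–O and C6–O bonds under acid or with zerovalent palladium, and attack of hydrides or alkoxides on the esters must all be avoided late in the route, so each group is best introduced in its final form. The C4=C5 alkene forbids late hydrogenation and would compete in any oxidation aimed at C1=C2. The enabling feature is the C3–C4=C5–C6 unit with cis oxygens at C3 and C6: it is the retron of a [4+2] cycloaddition between a C6=C1–C2=C3 diene (OMe and OBz at its termini, C7 on C1) and a two-carbon C4=C5 partner, which leaves C1=C2 exactly where the cis-diol is required. Because that partner would have to be an alkyne, C4 and C5 are brought in as the carbons of a fumarate and converted into the alkene only at the end.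

## Retrosynthesis

**17 to 16.** A carboxyl group is placed on each of C4 and C5, giving diacid 16; the forward reaction is an anodic oxidative bis-decarboxylation. Carrying C4=C5 through the route is not possible because it would not survive the osmylation meant for C1=C2. The usual alkyne equivalents (sulfonyl- or nitro-substituted dienophiles) are unmasked with reducing metals or strong base, which the benzoates and the acetate do not tolerate. Diacid 16 is a saturated ring that can be oxidised and hydrogenolysed freely. The forward step must oxidise two carboxylates at platinum in a weakly basic medium without ester cleavage and without capture of a transient C4 cation by the C3 benzoate.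

**16 to 13.** Diacid 16 comes from dibenzyl ester 15 by hydrogenolysis, 15 from diol 14 by acetylation of the secondary C2 hydroxyl, and 14 from cyclohexene 13 by cutting C1–O and C2–O (cis-dihydroxylation). Benzyl esters are the one carboxyl protection removable beside two benzoates and an acetate, and no alkene is present when they are cleaved. Osmylation is preferred to epoxidation and opening, which would give the trans diol. In 13 both allylic oxygens lie on one face, so the oxidant is sent to the other and C1/C2 are set relative to C3/C6. The tertiary C1 hydroxyl needs no protection.

**13 to 11 and 12.** Cyclohexene 13 is cut at C3–C4 and C5–C6 into diene 11 and dibenzyl fumarate 12. This cut delivers the skeleton, both allylic oxygens in their cis relationship and every acyl and methyl group in final form from two flat, achiral pieces. The direct cut across the existing alkene of 17 (C1–C6 and C2–C3) would need an electron-rich enol dienophile and would have to create the quaternary C1 in the cycloaddition. Three things are asked of the forward reaction: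
- a chiral Lewis acid must expose one face of the bound fumarate;
- the bound ester must sit endo;
- the unsymmetrical diene must keep one orientation relative to the bound ester.

The third point matters. A symmetrical fumarate removes the constitutional regiochemistry but not its stereochemical consequence: turning the diene end for end on the same fumarate face uses the other diene face and gives the enantiomeric C3/C6 pair. The difference in donor strength between the methoxy and benzoyloxy termini is relied on to fix this orientation. The C4/C5 configuration itself is irrelevant.

**11 to 9.** Both oxygens of diene 11 must point outward, so that the s-cis conformation is accessible and C3 and C6 emerge cis. Diene 11 is traced to acetal 10 by adding methanol across C6=C1 (forward: silyl triflate/amine elimination), and 10 to aldehyde 9 by returning the enol benzoate to the C3 aldehyde. Making the acid-labile methyl enol ether last keeps it away from every oxidant. Both eliminations must give the outward geometry; this is the soft spot of the front end and is treated under the risks.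

**9 to 1 and 2.** Aldehyde 9 is the ozonolysis product of terminal alkene 7 (through ozonide 8); the allyl group is a masked C2–C3 acetaldehyde unit. Alkene 7 is the benzoate of alcohol 5 (from benzoyl chloride 6), 5 is the reduction product of ester 4, and 4 is cut at C1–C2 into lithium enolate 3 of methyl 3,3-dimethoxypropanoate 1 and allyl bromide 2. Ester 1 already holds C6 at the aldehyde oxidation level with its methoxy group, C1 and C7. The C1 stereocentre formed in the alkylation is of no consequence because C1 becomes sp2 in 11.

## Roads not taken

**Alternative 1:** The ring is cut at C1–C6 and traced to a carbohydrate, the D-gluco-configured 1,5-lactone A2, which carries an (E)-2-methoxyvinyl group on its carbinol carbon (the future C4). Forward, enolisation and O-silylation of A2 followed by Ireland–Claisen rearrangement would form C1–C6, break the lactone C4–O bond, create C4=C5 and, after hydrolysis of the silyl ester, give acid A1.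
- Merits: C2 and C3 come from the chiral pool; the [3,3] shift transfers chirality to C1 and C6 in one event; the alkene arrives in place without masking.
- Weak points: the lactone enolate carries a β-silyloxy group and can eliminate before it is silylated. The ring forces a boat-like transition state, so the C6 configuration rests on a vinyl ether geometry that a methoxymethylene Wittig reaction does not control. A1 still needs reduction of the carboxyl group to C7 and differentiation of three identical triethylsilyl ethers into a free tertiary alcohol, an acetate and a benzoate. A2 is many steps from glucose.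
- Comparison: in absolute stereocontrol this road is better than the chosen one, whose catalyst sense must be verified, and it needs no electrochemistry. The chosen plan sets against this a much shorter sequence and oxygen substituents that leave the key step in final form.

**Alternative 2:** The cut is the C2–O bond, leading back to the achiral p-quinol A4. Under a chiral phosphoric acid the C1 hydroxyl of A4 would form a hemiacetal with acetaldehyde, whose hydroxyl adds to C2 of one of the two enantiotopic enone arms to give the cis-fused dioxolane A3.
- Merits: A4 is one oxidative dearomatisation from a phenol; the step is catalytic and sets the quaternary C1 and C2 cis in one operation.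
- Weak points: A3 has a ketone at C4, a methylene at C3 and an alkene at C5=C6, whereas the target needs oxygen at C3, methoxy at C6 and the alkene at C4=C5. This calls for a stereoselective α-oxygenation at C3, a stereoselective oxa-Michael addition of methanol at C6 and a carbonyl-to-alkene transposition, all under substrate control, followed by acetal removal beside esters.
- Comparison: this road reaches its first chiral intermediate faster and from a cheaper starting material, and in that respect is better. The chosen plan sets against it that C3 and C6 are fixed in the step that closes the ring, so no oxidation-state shuffling remains afterwards.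

**Alternative 3:** The cut is C1–C2. The acyclic keto-aldehyde A6, with a (Z)-C4=C5 alkene and the C3 and C6 stereocentres, would be closed by SmI2 (divalent samarium) in a pinacol coupling to give cis-diol A5.
- Merits: the most hindered bond and the cis-diol arise together; the alkene is present from the start; C3 and C6 can be taken from the chiral pool.
- Weak points: A6 is a skipped (Z)-ene flanked by two oxygenated allylic stereocentres and is prone to conjugation and epimerisation. Both α-oxygen substituents of the C1 ketone (C6-OMe and C7-OSi) can be cleaved reductively by SmI2 in competition with ketyl coupling. The face of the diol relative to C3/C6 is not assured. The silyl ethers must later be exchanged for benzoates, with a risk of acetyl migration on desilylation.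
- Comparison: the ring closure is more direct than cycloaddition followed by unmasking, and the later acylation sequence is short. The chosen plan offers instead a stable, achiral key-step precursor made in six routine steps and a relative configuration dictated by orbital symmetry, not by a chelate.

Key step: step 7

Assumption: the facial sense of the (R)-configured oxazaborolidinium catalyst is assigned from its binding model for α,β-unsaturated esters and must be confirmed on 13; the (S)-catalyst is equally accessible.
Assumption: 13 to 16 are drawn as the endo/ortho diastereomer; exo/meta addition would give the same 17.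

## Route

Step 1
Reactants: 1 methyl 3,3-dimethoxypropanoate; 2 allyl bromide (3-bromoprop-1-ene)
Product: 4 methyl 2-(dimethoxymethyl)pent-4-enoate (racemic), via lithium ester enolate 3 (not isolated)
Conditions: LiN(i-Pr)2, THF, −78 °C; then 2, −78 to −30 °C
Reagents that add atoms: none
Why: Ester enolate alkylation (SN2 on an allylic bromide); at −78 °C the lithium enolate should be alkylated faster than it loses methoxide. The new C1 centre is racemic and is erased in step 6.

Step 2
Reactants: 4 methyl 2-(dimethoxymethyl)pent-4-enoate
Product: 5 2-(dimethoxymethyl)pent-4-en-1-ol (racemic)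
Conditions: LiAlH4, THF, 0 °C; aqueous NaOH work-up
Reagents that add atoms: none
Why: Hydride reduction of the ester to the primary alcohol (the future C7-OH); acetal and terminal alkene are inert, and the basic work-up protects the acetal.

Step 3
Reactants: 5 2-(dimethoxymethyl)pent-4-en-1-ol; 6 benzoyl chloride
Product: 7 2-(dimethoxymethyl)pent-4-en-1-yl benzoate (racemic)
Conditions: pyridine, DMAP (cat.), CH2Cl2, 0 °C to rt
Reagents that add atoms: none
Why: Acylation of a primary alcohol (nucleophilic acyl substitution); the C7 benzoate is installed in its final form.

Step 4
Reactants: 7 2-(dimethoxymethyl)pent-4-en-1-yl benzoate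
Product: 9 2-(dimethoxymethyl)-4-oxobutyl benzoate (racemic), via ozonide 8 (not isolated)
Conditions: O3, CH2Cl2, −78 °C; then PPh3, −78 °C to rt
Reagents that add atoms: ozone, [O-][O+]=O
Why: Ozonolysis of the only alkene with reductive work-up gives C3 at the aldehyde level. Working without methanol or acid keeps the aldehyde and the acetal from exchanging.

Step 5
Reactants: 9 2-(dimethoxymethyl)-4-oxobutyl benzoate
Product: 10 (E)-3-[(benzoyloxy)methyl]-4,4-dimethoxybut-1-en-1-yl benzoate (racemic)
Conditions: (PhCO)2O, Et3N, DMAP (cat.), toluene, 80 °C
Reagents that add atoms: benzoic anhydride, O=C(OC(=O)c1ccccc1)c1ccccc1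
Why: Enol ester formation by amine-mediated enolisation and O-acylation of the aldehyde. The (E) isomer, with the acyloxy group away from the branched C1, is expected to be favoured; any (Z) isomer is removed by chromatography.

Step 6
Reactants: 10 (E)-3-[(benzoyloxy)methyl]-4,4-dimethoxybut-1-en-1-yl benzoate
Product: 11 (1E,3Z)-3-[(benzoyloxy)methyl]-4-methoxybuta-1,3-dien-1-yl benzoate
Conditions: Me3SiOTf, i-Pr2NEt, CH2Cl2, −20 °C to rt; NaHCO3 quench; chromatography on Et3N-deactivated silica
Reagents that add atoms: none
Why: Acetal-to-enol-ether elimination: the silyl triflate ionises the acetal to an oxocarbenium ion and the amine removes the doubly activated C1 proton, driven by conjugation with the enol benzoate. The C6=C1 geometry is not enforced by the mechanism; the (3Z) isomer should be favoured if the C7 benzoate bridges the oxocarbenium ion (anti elimination from the bridged ion places OMe cis to C7), and any (3E) isomer is separated.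

Step 7
Reactants: 11 (1E,3Z)-3-[(benzoyloxy)methyl]-4-methoxybuta-1,3-dien-1-yl benzoate; 12 dibenzyl fumarate
Product: 13 dibenzyl (3S,4S,5S,6S)-3-(benzoyloxy)-1-[(benzoyloxy)methyl]-6-methoxycyclohex-1-ene-4,5-dicarboxylate (target numbering; C3-OBz, C6-OMe and the C5 ester on one face, the C4 ester on the other)
Conditions: (R)-1-(2-methylphenyl)-3,3-diphenyltetrahydro-1H,3H-pyrrolo[1,2-c][1,3,2]oxazaborole (20 mol%), (CF3SO2)2NH (18 mol%), CH2Cl2, −78 to −40 °C; Et3N quench
Reagents that add atoms: none
Why: The N-protonated oxazaborolidine binds one ester carbonyl of 12 through B–O coordination reinforced by an α-C–H···O contact, which lowers the LUMO and lets an aryl group of the catalyst cover one π-face; the s-cis diene 11 then adds in a concerted, asynchronous [4+2] cycloaddition, the closest known reaction type being oxazaborolidinium-catalysed Diels–Alder additions of fumarate esters to oxygenated dienes. The six-membered ring is closed by intermolecular [4+2] cycloaddition, C3–C4 and C5–C6 forming suprafacially on both partners. C3 and C6 emerge cis because both oxygens occupy outward positions of the (1E,3Z)-diene, and C4 and C5 are trans because the fumarate geometry is transferred. The bound ester is expected endo and next to the methoxy-bearing terminus (methoxy being the stronger donor, C3 is the more nucleophilic end and bonds first to the carbon β to the activated carbonyl), which places the C5 ester cis to C6-OMe. The absolute configuration follows from the shielded face of the bound fumarate, relayed to the diene face by this endo/ortho orientation. The step therefore needs π-facial selectivity on the fumarate and one consistent orientation of the diene relative to the bound ester: endo/ortho and exo/meta adducts give 17 after loss of both carboxyl groups, whereas endo/meta and exo/ortho adducts would lead to its enantiomer. The donor difference between OMe and OBz and the endo preference of the activated carbonyl secure this, and diene isomers with an inward oxygen cannot reach the s-cis conformation.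

Step 8
Reactants: 13 dibenzyl (3S,4S,5S,6S)-3-(benzoyloxy)-1-[(benzoyloxy)methyl]-6-methoxycyclohex-1-ene-4,5-dicarboxylate
Product: 14 dibenzyl (1S,2S,3R,4S,5S,6S)-3-(benzoyloxy)-1-[(benzoyloxy)methyl]-1,2-dihydroxy-6-methoxycyclohexane-4,5-dicarboxylate (C1-OH and C2-OH cis, on the face opposite to C3-OBz and C6-OMe)
Conditions: OsO4 (5 mol%), N-methylmorpholine N-oxide, citric acid, t-BuOH/acetone/H2O, rt; Na2SO3 quench
Reagents that add atoms: osmium tetroxide, O=[Os](=O)(=O)=O; N-methylmorpholine N-oxide, C[N+]1([O-])CCOCC1; water, O
Why: Catalytic osmium tetroxide cis-dihydroxylation ([3+2] addition, hydrolysis of the osmate ester). Both allylic oxygens (C3, C6) lie on one face, so the oxidant adds anti to them and sets C1 and C2 together; the slightly acidic citrate medium speeds turnover on the electron-poor alkene and suppresses benzoyl migration.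

Step 9
Reactants: 14 dibenzyl (1S,2S,3R,4S,5S,6S)-3-(benzoyloxy)-1-[(benzoyloxy)methyl]-1,2-dihydroxy-6-methoxycyclohexane-4,5-dicarboxylate
Product: 15 dibenzyl (1R,2S,3R,4S,5S,6S)-2-acetoxy-3-(benzoyloxy)-1-[(benzoyloxy)methyl]-1-hydroxy-6-methoxycyclohexane-4,5-dicarboxylate
Conditions: Ac2O, pyridine, DMAP (cat.), CH2Cl2, 0 °C
Reagents that add atoms: acetic anhydride, CC(=O)OC(C)=O
Why: DMAP-catalysed acetylation; the secondary C2 hydroxyl reacts, while the tertiary C1 hydroxyl on a fully substituted carbon is not acylated under these mild conditions.

Step 10
Reactants: 15 dibenzyl (1R,2S,3R,4S,5S,6S)-2-acetoxy-3-(benzoyloxy)-1-[(benzoyloxy)methyl]-1-hydroxy-6-methoxycyclohexane-4,5-dicarboxylate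
Product: 16 (1R,2S,3R,4S,5S,6S)-2-acetoxy-3-(benzoyloxy)-1-[(benzoyloxy)methyl]-1-hydroxy-6-methoxycyclohexane-4,5-dicarboxylic acid
Conditions: H2 (1 atm), Pd/C (10% Pd), EtOAc, rt
Reagents that add atoms: none
Why: Hydrogenolysis of the two benzyl esters; the molecule holds no alkene at this stage, and benzoates, acetate and methyl ether are inert.

Step 11
Reactants: 16 (1R,2S,3R,4S,5S,6S)-2-acetoxy-3-(benzoyloxy)-1-[(benzoyloxy)methyl]-1-hydroxy-6-methoxycyclohexane-4,5-dicarboxylic acid
Product: 17 [(1R,2S,3R,6S)-2-acetoxy-3-(benzoyloxy)-1-hydroxy-6-methoxycyclohex-4-en-1-yl]methyl benzoate (target)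
Conditions: constant-current electrolysis, Pt anode and Pt cathode, undivided cell, pyridine/H2O (9:1), Et3N, 10–15 °C
Reagents that add atoms: none
Why: Anodic oxidative bis-decarboxylation of a vicinal diacid (Kolbe-type two-electron oxidation): loss of the first CO2 gives a C4 or C5 radical/cation that expels the neighbouring carboxylate as CO2 to form C4=C5. The trans arrangement of the acids is no obstacle, and C1, C2, C3 and C6 are untouched.

## Compound list

1 | methyl 3,3-dimethoxypropanoate | COC(OC)CC(=O)OC | starting material
2 | allyl bromide (3-bromoprop-1-ene) | C=CCBr | starting material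
3 | lithium enolate of 1 (lithium 1,3,3-trimethoxyprop-1-en-1-olate) | [Li+].[O-]C(OC)=CC(OC)OC | intermediate (not isolated)
4 | methyl 2-(dimethoxymethyl)pent-4-enoate (racemic) | COC(OC)C(CC=C)C(=O)OC | intermediate
5 | 2-(dimethoxymethyl)pent-4-en-1-ol (racemic) | COC(OC)C(CO)CC=C | intermediate
6 | benzoyl chloride | O=C(Cl)c1ccccc1 | starting material
7 | 2-(dimethoxymethyl)pent-4-en-1-yl benzoate (racemic) | COC(OC)C(COC(=O)c1ccccc1)CC=C | intermediate
8 | 2-(dimethoxymethyl)-3-(1,2,4-trioxolan-3-yl)propyl benzoate (ozonide, diastereomer mixture) | COC(OC)C(COC(=O)c1ccccc1)CC1OCOO1 | intermediate (not isolated)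
9 | 2-(dimethoxymethyl)-4-oxobutyl benzoate (racemic) | COC(OC)C(COC(=O)c1ccccc1)CC=O | intermediate
10 | (E)-3-[(benzoyloxy)methyl]-4,4-dimethoxybut-1-en-1-yl benzoate (racemic) | COC(OC)C(COC(=O)c1ccccc1)/C=C/OC(=O)c1ccccc1 | intermediate
11 | (1E,3Z)-3-[(benzoyloxy)methyl]-4-methoxybuta-1,3-dien-1-yl benzoate | CO/C=C(/C=C/OC(=O)c1ccccc1)COC(=O)c1ccccc1 | intermediate
12 | dibenzyl fumarate | O=C(OCc1ccccc1)/C=C/C(=O)OCc1ccccc1 | starting material
13 | dibenzyl (3S,4S,5S,6S)-3-(benzoyloxy)-1-[(benzoyloxy)methyl]-6-methoxycyclohex-1-ene-4,5-dicarboxylate | CO[C@H]1[C@@H](C(=O)OCc2ccccc2)[C@H](C(=O)OCc2ccccc2)[C@@H](OC(=O)c2ccccc2)C=C1COC(=O)c1ccccc1 | intermediate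
14 | dibenzyl (1S,2S,3R,4S,5S,6S)-3-(benzoyloxy)-1-[(benzoyloxy)methyl]-1,2-dihydroxy-6-methoxycyclohexane-4,5-dicarboxylate | CO[C@H]1[C@@H](C(=O)OCc2ccccc2)[C@H](C(=O)OCc2ccccc2)[C@@H](OC(=O)c2ccccc2)[C@H](O)[C@@]1(O)COC(=O)c1ccccc1 | intermediate
15 | dibenzyl (1R,2S,3R,4S,5S,6S)-2-acetoxy-3-(benzoyloxy)-1-[(benzoyloxy)methyl]-1-hydroxy-6-methoxycyclohexane-4,5-dicarboxylate | CO[C@H]1[C@@H](C(=O)OCc2ccccc2)[C@H](C(=O)OCc2ccccc2)[C@@H](OC(=O)c2ccccc2)[C@H](OC(C)=O)[C@@]1(O)COC(=O)c1ccccc1 | intermediate
16 | (1R,2S,3R,4S,5S,6S)-2-acetoxy-3-(benzoyloxy)-1-[(benzoyloxy)methyl]-1-hydroxy-6-methoxycyclohexane-4,5-dicarboxylic acid | CO[C@H]1[C@@H](C(=O)O)[C@H](C(=O)O)[C@@H](OC(=O)c2ccccc2)[C@H](OC(C)=O)[C@@]1(O)COC(=O)c1ccccc1 | intermediate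
17 | [(1R,2S,3R,6S)-2-acetoxy-3-(benzoyloxy)-1-hydroxy-6-methoxycyclohex-4-en-1-yl]methyl benzoate | CO[C@H]1C=C[C@@H](OC(=O)c2ccccc2)[C@H](OC(C)=O)[C@@]1(O)COC(=O)c1ccccc1 | target

## Step count and least certain steps

Total step count: 11. Longest linear sequence: 11 steps (1 to 17); 2, 6 and 12 enter as commercial reagents.

**Step 7 (key step).** Three processes threaten it. The strongly acidic catalyst may consume the diene (protonation of the enol ether, ionisation of the allylic C7 benzoate) faster than it cycloadds. A stepwise Mukaiyama–Michael pathway may replace the concerted addition. Leakage between diene orientations relative to the bound ester would erode the enantiomeric purity once C4 and C5 are stripped. The fallback sets out from 11 and replaces the symmetrical diester by an unsymmetrical, two-point-binding dienophile, benzyl (E)-4-oxo-4-(2-oxo-1,3-oxazolidin-3-yl)but-2-enoate F1 (one step from monobenzyl fumarate). The catalyst is the milder divalent copper complex [Cu(t-Bu-box)](SbF6)2, where t-Bu-box is 2,2′-(propane-2,2-diyl)bis(4-tert-butyl-4,5-dihydrooxazole), in the enantiomeric form that delivers the required face. Chelation of the imide fixes which carbonyl is activated and endo, so the orientation is no longer left to the donor difference alone. The adduct, benzyl 3-(benzoyloxy)-1-[(benzoyloxy)methyl]-6-methoxy-5-(2-oxo-1,3-oxazolidine-3-carbonyl)cyclohex-1-ene-4-carboxylate F2, is treated with LiOCH2Ph in THF at −78 °C, which exchanges the oxazolidinone for benzyl alkoxide and comes back to the route at 13.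

**Step 11.** The transient C4 cation may be captured by the neighbouring C3 benzoate (bridged dioxolanylium ion, then acyl shift or hydroxy ester), radicals may couple, and the basic aqueous medium may slowly cleave or shift esters. The fallback sets out from 16 and reaches 17 by a chemical oxidant in place of the electrode: Pb(OAc)4 (tetravalent lead) in anhydrous pyridine under O2 at 50–60 °C. Decarboxylation then proceeds within lead carboxylates without a long-lived free cation and without water; it makes no new compound (F0).

**Step 6.** The geometry of the new C6=C1 bond may come out wrong or mixed, and the silyl triflate may attack the enol benzoate. The fallback sets out from 10. Mild aqueous acid (H2O, acidic ion-exchange resin, acetone) hydrolyses the acetal, and the β,γ-unsaturated aldehyde moves into conjugation to give (E)-2-formylbut-2-ene-1,4-diyl dibenzoate F3. HC(OMe)3 with pyridinium p-toluenesulfonate converts it into (E)-2-(dimethoxymethyl)but-2-ene-1,4-diyl dibenzoate F4. Me3SiOTf/i-Pr2NEt then effects a 1,4-elimination through the s-trans unsaturated oxocarbenium ion with loss of a C3 proton, returning to 11. In this mode the s-trans ion places OMe trans to C2, and allylic strain against the C1 substituents places OBz outward. The detour also accepts (Z)-10.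

**Step 5.** Enolisation may give a substantial share of the (Z)-enol benzoate, or the aldehyde may self-condense under the amine. The fallback replaces kinetic control by thermodynamic correction: the E/Z mixture of 10 is equilibrated by reversible thiyl-radical addition and elimination (PhSSPh, light, benzene), which should enrich the less hindered (E) isomer. It sets out from 10 and returns to 10 without a new compound (F0).

**Step 8.** Osmylation of the hindered, electron-poor trisubstituted alkene may be slow, and a long reaction time invites benzoyl migration onto the new hydroxyls. The fallback sets out from 13 and reaches 14 with a different, far more electrophilic oxidant: RuO4 generated from RuCl3 (cat.) and NaIO4 in EtOAc/MeCN/H2O at 0 °C for a few minutes. It adds to the same, less hindered face and leaves no time for acyl migration; no new compound is made (F0).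

## Further compounds

F1 | step 7 | benzyl (E)-4-oxo-4-(2-oxo-1,3-oxazolidin-3-yl)but-2-enoate | O=C(OCc1ccccc1)/C=C/C(=O)N1CCOC1=O
F2 | step 7 | benzyl (3S,4S,5S,6S)-3-(benzoyloxy)-1-[(benzoyloxy)methyl]-6-methoxy-5-(2-oxo-1,3-oxazolidine-3-carbonyl)cyclohex-1-ene-4-carboxylate (target numbering) | CO[C@H]1[C@@H](C(=O)N2CCOC2=O)[C@H](C(=O)OCc2ccccc2)[C@@H](OC(=O)c2ccccc2)C=C1COC(=O)c1ccccc1
F0 | step 11 | none | none
F3 | step 6 | (E)-2-formylbut-2-ene-1,4-diyl dibenzoate | O=C/C(COC(=O)c1ccccc1)=C/COC(=O)c1ccccc1
F4 | step 6 | (E)-2-(dimethoxymethyl)but-2-ene-1,4-diyl dibenzoate | COC(OC)/C(COC(=O)c1ccccc1)=C/COC(=O)c1ccccc1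
F0 | step 5 | none | none
F0 | step 8 | none | none
A1 | alternative 1 | 6-methoxy-1,2,3-tris(triethylsilyloxy)cyclohex-4-ene-1-carboxylic acid (target configuration at C1, C2, C3, C6) | CO[C@H]1C=C[C@@H](O[Si](CC)(CC)CC)[C@H](O[Si](CC)(CC)CC)[C@@]1(O[Si](CC)(CC)CC)C(=O)O
A2 | alternative 1 | (E)-6,7-dideoxy-7-methoxy-2,3,4-tris-O-(triethylsilyl)-D-gluco-hept-6-enono-1,5-lactone | O=C1O[C@H](/C=C/OC)[C@@H](O[Si](CC)(CC)CC)[C@H](O[Si](CC)(CC)CC)[C@H]1O[Si](CC)(CC)CC
A3 | alternative 2 | cis-fused ethylidene acetal of 4-[(benzoyloxy)methyl]-4,5-dihydroxycyclohex-2-en-1-one (target configuration at C1 and C2) | C1=CC(=O)C[C@H](O[C@H](C)O2)[C@@]12COC(=O)c1ccccc1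
A4 | alternative 2 | (1-hydroxy-4-oxocyclohexa-2,5-dien-1-yl)methyl benzoate | O=C1C=CC(O)(COC(=O)c2ccccc2)C=C1
A5 | alternative 3 | 3-(tert-butyldimethylsilyloxy)-1-[(tert-butyldimethylsilyloxy)methyl]-6-methoxycyclohex-4-ene-1,2-diol (target configuration) | CO[C@H]1C=C[C@@H](O[Si](C)(C)C(C)(C)C)[C@H](O)[C@@]1(O)CO[Si](C)(C)C(C)(C)C
A6 | alternative 3 | (2R,5S,3Z)-2,7-bis(tert-butyldimethylsilyloxy)-5-methoxy-6-oxohept-3-enal | O=C[C@H](O[Si](C)(C)C(C)(C)C)/C=C\[C@H](OC)C(=O)CO[Si](C)(C)C(C)(C)C
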